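## Structural features

The target is a 5,6,7,8-tetrahydroquinoline: a pyridine ring (N1, C2, C3, C4, C4a, C8a) fused through the C4a–C8a bond to a six-membered carbocycle (C4a, C5, C6, C7, C8, C8a). C6 is an all-carbon quaternary centre and the only stereocentre, of (S) configuration. It carries a 3,4-dimethoxyphenyl group and a two-carbon arm Cα–Cβ that ends in an N-methylformamide, so no neighbouring stereocentre is available to relay its configuration. The sensitive groups are the tertiary formamide (hydrolysis, hydride reduction), the basic and nucleophilic pyridine nitrogen (quaternisation, binding to metals), the two picolylic methylenes C5 and C8, and the electron-rich dimethoxyaryl ring. The real difficulty is the absolute configuration of C6: three of its four substituents are methylene groups, and the two ring methylenes C5 and C7 differ only in their distance from the pyridine. The structure hides a pyrrolidine: with nitrogen bonded to the picolylic C5, the atoms N–C5–C6–Cα–Cβ form a five-membered ring cis-fused to the carbocycle across C5–C6, and in that tricycle C5 and C6 are adjacent stereocentres. The tricycle is the [3+2] adduct of an azomethine ylide spanning C5–N–Cβ with a 1,1-disubstituted styrene C6=Cα held by the C7–C8 tether, and its extra C5–N bond is picolylic and therefore open to hydrogenolysis. The key step exploits exactly this.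

## Logic of the disconnections

**20 to 18.** The N–CH3 bond is cut first. The formamide N–H is the most acidic site of 18, so the methyl group can be put on last through the amidate 19. The gain is small but it leaves a nitrogen that carries only the formyl group. The forward step must alkylate the amide nitrogen faster than the pyridine nitrogen.

**18 to 17.** The N–CHO bond is cut, which leaves a primary amine. The forward step is a simple acylation by a formyl donor and only has to stop at the monoformyl stage.

**17 to 15.** In the backward sense two bonds are made: N to the picolylic C5, and N to a 1-phenylethyl group. This converts the open aminoethyl arm into a pyrrolidine, creates C5 as a relay stereocentre next to C6, and places a removable stereocontrolling group on nitrogen. The gain is the cycloadduct retron. The forward step must cleave both benzylic-type C–N bonds by hydrogenolysis (through 16) without saturating the pyridine.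

**15 to 8 and 12.** Three bonds are cut: C5–C6, Cα–Cβ and C5–N. This is the retro-[3+2] cycloaddition of the ylide 14, which arises from 8 and 12 through 13 with loss of carbon dioxide. Two rings, three skeletal bonds and both stereocentres disappear, and all stereochemistry is removed from the carbon skeleton. The forward step needs the dipole to add to the tethered alkene with the right regiochemistry, a cis ring fusion and a bias for one alkene face.

**8 to 6.** The aldehyde is traced to a nitrile by functional-group interconversion. The nitrile is a latent aldehyde that survives carbanion and cross-coupling chemistry and acidifies the neighbouring methyl group of 1. The forward step must stop the reduction at the aldimine stage (7).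

**6 to 4 and 5.** The bond between the aryl ring and the alkene carbon C6 is cut. Making the styrene by cross-coupling avoids a carbonyl methylenation and a ketone intermediate. The forward step needs a clean coupling at a 2-bromoalkene in the presence of a pyridine and a nitrile.

**4 to 1 and 2.** The C7–C8 bond is cut between the picolylic carbon and the allyl unit. C8 becomes a lateral carbanion (3) and C7 an allylic bromide, and both partners are commercial. The forward step must monoalkylate and must react at the allylic, not the vinylic, bromide.

**12 to 11, then to 9 and 10.** The acid is traced to its ethyl ester, and the N–CH2 bond is then cut. The stereocentre of the auxiliary comes from the commercial amine 9. The forward steps must stop at monoalkylation and leave the benzylic centre untouched.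

## Other disconnections considered

**Alternative 1:** The carbocycle is cut at C6–C7 and C4a–C5, the two bonds of a cyclohexene retron, so the carbocycle is made first and the pyridine later.

- **Forward step.** 2-(3,4-Dimethoxyphenyl)prop-2-enal A1 and the 1-amino-3-silyloxybutadiene A2 would undergo a [4+2] cycloaddition under a chiral salen complex of trivalent chromium, (salen)CrSbF6. Acidic work-up would unmask the ketone and eliminate the amine to give the 4-aryl-4-formylcyclohexenone A3, with C6 already quaternary and the carbonyl at the future C8a.
- **In its favour.** The stereocentre is set by a catalyst in a reaction type established for α-substituted acroleins, and both components are simple and achiral. On absolute stereocontrol this plan is the better of the two, because the chosen route relies on an auxiliary of uncertain bias.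
- **Against it here.** A3 contains neither the pyridine nor Cβ and the nitrogen. Its formyl carbon is Cα, so a one-carbon homologation and an amination are needed beside an enone. The pyridine must then be annulated across C8a–C4a. The configuration of A3 is defined only by the difference between the unsaturated arm (C7=C8) and the saturated arm (C5, C4a). A 4,4-disubstituted cyclohexanone is achiral, so the ring fusion would have to be directed to C4a before the double bond is reduced.
- **Comparison.** In mechanism the two key steps are both concerted cycloadditions and are equal in the reliability of bond formation. In structure the chosen step delivers two rings, three bonds and every skeletal atom, against one ring and two bonds. In step economy an estimated seven or eight steps would follow A3, against three after 15.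

**Alternative 2:** The cut is C4a–C5, read as the result of a ring expansion in which C5 and C7 are the two methylenes of a cyclobutanol whose carbinol carbon is C8.

- **Forward step.** The cyclobutanol A4 carries the 3-bromopyridin-2-yl group at the carbinol carbon and the aryl group and the carbamate-protected aminoethyl arm at the opposite ring carbon. With a chiral palladium catalyst, zerovalent palladium would insert into the C4a–Br bond and the tertiary alkoxide would bind. β-Carbon elimination would break one of the two enantiotopic bonds at C8, and reductive elimination would close C4a–C5 to give the 8-oxotetrahydroquinoline A5.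
- **In its favour.** The stereocentre is catalyst-controlled, and the pyridine and the complete N-methylated arm are present from the start. No C–N hydrogenolysis and no late N-methylation next to a pyridine are needed, and on this point (a safer endgame) it is better than the chosen plan.
- **Against it here.** A4 is costly to reach: a four-membered ketone with a quaternary carbon must be made and a metallated bromopyridine added to it. It would arise as two carbinol diastereomers. The carbinol centre decides which methylene the catalyst recognises, so the two diastereomers should lead to opposite configurations at C6 and a single diastereomer is required. The C8 carbonyl must afterwards be removed next to the pyridine, and the carbamate exchanged for formyl.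
- **Comparison.** The mechanism (enantiotopic bond selection in a β-carbon elimination) rests on a narrower base of precedent than a dipolar cycloaddition. In structure it forms one ring and one bond. In step economy it is expected to be longer, roughly eleven steps in the longest line against seven.

**Alternative 3:** The cut is C8–C8a, the bond between the carbocycle and the pyridine carbon next to nitrogen.

- **Forward step.** In the 3-picolyl compound A6 the future C6 carries the aryl group and two vinyl groups. It would be treated with zerovalent nickel, Ni(cod)2, a chiral N-heterocyclic carbene and AlMe3. The Lewis acid binds the pyridine nitrogen, nickel activates the adjacent C8a–H bond and adds it in anti-Markovnikov fashion to one of the two enantiotopic vinyl groups. This closes the six-membered ring and leaves the other vinyl group in A7.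
- **In its favour.** The step is an isomerisation with complete atom economy, needs no protecting group or auxiliary, starts from an intact pyridine and sets the stereocentre by catalyst. On atom economy and on the absence of any sacrificial group it is better than the chosen plan.
- **Against it here.** The tether sits at C3 of the pyridine, so closure at C4 competes with closure at C2 (C8a), and Lewis-acid-assisted nickel catalysis often prefers positions remote from the complexed nitrogen. The catalyst must also enforce endo regiochemistry and distinguish two vinyl groups on a crowded quaternary carbon, for which precedent is limited. A6 itself needs a quaternary carbon bearing two vinyl groups. The remaining vinyl group of A7 must still be turned into the N-methylformamidoethyl arm by anti-Markovnikov functionalisation, amination and formylation.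
- **Comparison.** In mechanism it is a C–H activation with three simultaneous selectivity demands, against a cycloaddition with one (facial). In structure it forms one ring and one bond, against two rings and three bonds. In step economy the two are about equal in total count.

Key step: step 6

Assumption: the sense of facial induction by the 1-phenylethyl group cannot be predicted with confidence. The enantiomer of the amine that gives 15, the (3aS,9bR) cycloadduct, is chosen by trial; only this ring configuration matters downstream, because the auxiliary is excised in step 7.

## Route

Step 1
Reactants: 1 2-methylpyridine-3-carbonitrile; 2 2,3-dibromoprop-1-ene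
Product: 4 2-(3-bromobut-3-en-1-yl)pyridine-3-carbonitrile, via picolyllithium 3 (not isolated)
Conditions: LiN(iPr)2 (1.0 equiv.), THF, −78 °C; cannulated into 2 (1.5 equiv.), THF, −78 → −20 °C
Reagents that add atoms: none
Why: Lateral (picolylic) lithiation: the 2-methyl group is acidified by the ring nitrogen and the ortho nitrile, and the carbanion displaces the allylic bromide of 2 by SN2 while the vinylic bromide is inert; low temperature and inverse addition to excess 2 suppress self-condensation and double alkylation.

Step 2
Reactants: 4 2-(3-bromobut-3-en-1-yl)pyridine-3-carbonitrile; 5 (3,4-dimethoxyphenyl)boronic acid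
Product: 6 2-[3-(3,4-dimethoxyphenyl)but-3-en-1-yl]pyridine-3-carbonitrile
Conditions: PdCl2(dppf) (3 mol %), K2CO3, 1,4-dioxane/H2O, 80 °C
Reagents that add atoms: none
Why: Suzuki–Miyaura coupling: zerovalent palladium inserts into the C(sp2)–Br bond of the 2-bromoalkene, the boronate transfers the aryl group and reductive elimination gives the 1,1-disubstituted styrene; nitrile and pyridine are tolerated and no stereocentre is involved.

Step 3
Reactants: 6 2-[3-(3,4-dimethoxyphenyl)but-3-en-1-yl]pyridine-3-carbonitrile
Product: 8 2-[3-(3,4-dimethoxyphenyl)but-3-en-1-yl]pyridine-3-carbaldehyde, via N-aluminoaldimine 7 (not isolated)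
Conditions: iBu2AlH (1.3 equiv.), toluene, −78 °C; then 1 M aq. HCl, 0 °C → rt; NaHCO3
Reagents that add atoms: water, O
Why: Partial reduction of a nitrile: one hydride from iBu2AlH gives the N-aluminated aldimine 7, which is stable at −78 °C and is hydrolysed to the aldehyde on acidic work-up; the isolated styrene is not hydroaluminated at this temperature.

Step 4
Reactants: 9 1-phenylethan-1-amine; 10 ethyl bromoacetate
Product: 11 ethyl N-(1-phenylethyl)glycinate
Conditions: 9 (2 equiv.), K2CO3, MeCN, 0 °C → rt
Reagents that add atoms: none
Why: SN2 N-alkylation of a primary amine by an α-halo ester; excess amine and the α-branch of the amine hold the reaction at monoalkylation, and the benzylic stereocentre is not touched.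

Step 5
Reactants: 11 ethyl N-(1-phenylethyl)glycinate
Product: 12 N-(1-phenylethyl)glycine (zwitterion)
Conditions: LiOH·H2O, THF/H2O, rt; then aq. HCl to pH 6; desalting on a sulfonic acid resin
Reagents that add atoms: lithium hydroxide, [Li+].[OH-]
Why: Saponification of the ethyl ester (acyl–oxygen cleavage) and neutralisation to the isoelectric point give the free amino acid; the stereocentre is not α to the carbonyl and cannot epimerise.

Step 6
Reactants: 8 2-[3-(3,4-dimethoxyphenyl)but-3-en-1-yl]pyridine-3-carbaldehyde; 12 N-(1-phenylethyl)glycine (whichever enantiomer gives the (3aS,9bR) product)
Product: 15 (3aS,9bR)-3a-(3,4-dimethoxyphenyl)-1-(1-phenylethyl)-2,3,3a,4,5,9b-hexahydro-1H-pyrrolo[2,3-f]quinoline, via oxazolidin-5-one 13 (not isolated), via azomethine ylide 14 (not isolated)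
Conditions: 12 (2 equiv.), toluene, reflux, Dean–Stark trap; 8 added over 6 h (final 0.02 M)
Reagents that add atoms: none
Why: Condensation of the aldehyde of 8 with the secondary amino acid 12 gives an iminium carboxylate that closes to the oxazolidin-5-one 13, and thermal loss of CO2 (a 1,3-dipolar cycloreversion) leaves the non-stabilised azomethine ylide 14 with its dipole across C5–N–Cβ. The closest known reaction type is the decarboxylative generation of azomethine ylides from aldehydes and N-alkyl α-amino acids followed by intramolecular [3+2] cycloaddition to a tethered, unactivated alkene. The carbocycle (C4a–C5–C6–C7–C8–C8a) closes through the C5–C6 bond in a 6-exo sense relative to the alkene, and the pyrrolidine (N–C5–C6–Cα–Cβ) is the five-membered ring of the concerted, suprafacial cycloaddition itself, completed by the Cα–Cβ bond. The two-atom tether allows only the fused regiochemistry (C5 to the internal, aryl-bearing alkene carbon) and forces a cis ring fusion, so C9b (the former C5) is fixed relative to C3a (the future C6) by the tether. The absolute configuration of C3a follows from the alkene face that meets the dipole, and this is biased by the 1-phenylethyl group on nitrogen, whose C–H bond should lie in the dipole plane to avoid allylic strain so that methyl and phenyl shield the two faces unequally. The step needs chemoselectivity for cycloaddition over capture of 14 by a second aldehyde (secured by slow addition of 8 to excess 12 at high dilution), regioselectivity (tether) and facial selectivity (auxiliary, expected to be modest; the two cis-fused products are diastereomers and are to be separated by chromatography).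

Step 7
Reactants: 15 (3aS,9bR)-3a-(3,4-dimethoxyphenyl)-1-(1-phenylethyl)-2,3,3a,4,5,9b-hexahydro-1H-pyrrolo[2,3-f]quinoline
Product: 17 2-[(6S)-6-(3,4-dimethoxyphenyl)-5,6,7,8-tetrahydroquinolin-6-yl]ethan-1-amine, via secondary amine 16 (not isolated)
Conditions: H2 (4 bar), Pd(OH)2/C, MeOH/AcOH, 50 °C; then aq. NaOH
Reagents that add atoms: none
Why: Catalytic hydrogenolysis of benzylic-type C–N bonds: the 1-phenylethyl group should leave first (16), then the picolylic C9b–N bond is cleaved, which opens the pyrrolidine and erases the relay centre; acid keeps both nitrogens protonated so that they do not poison the catalyst, and the quaternary C6 is unaffected.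

Step 8
Reactants: 17 2-[(6S)-6-(3,4-dimethoxyphenyl)-5,6,7,8-tetrahydroquinolin-6-yl]ethan-1-amine
Product: 18 N-{2-[(6S)-6-(3,4-dimethoxyphenyl)-5,6,7,8-tetrahydroquinolin-6-yl]ethyl}formamide
Conditions: HCO2Et (solvent), reflux
Reagents that add atoms: ethyl formate, CCOC=O
Why: N-Formylation of a primary amine by aminolysis of a formate ester; the pyridine nitrogen is not acylated permanently and the stereocentre is remote.

Step 9
Reactants: 18 N-{2-[(6S)-6-(3,4-dimethoxyphenyl)-5,6,7,8-tetrahydroquinolin-6-yl]ethyl}formamide
Product: 20 N-{2-[(6S)-6-(3,4-dimethoxyphenyl)-5,6,7,8-tetrahydroquinolin-6-yl]ethyl}-N-methylformamide, via sodium amidate 19 (not isolated)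
Conditions: NaH (1.1 equiv.), THF/DMF, 0 °C; MeI (1.05 equiv.), 0 °C → rt
Reagents that add atoms: iodomethane, CI
Why: Deprotonation of the secondary formamide by NaH and SN2 N-methylation of the amidate 19; the anion is far more nucleophilic than the hindered 2,3-disubstituted pyridine nitrogen, so one equivalent of iodomethane at 0 °C should methylate the amide only.

## Compound list

1 | 2-methylpyridine-3-carbonitrile | Cc1ncccc1C#N | starting material
2 | 2,3-dibromoprop-1-ene | C=C(Br)CBr | starting material
3 | [(3-cyanopyridin-2-yl)methyl]lithium | [Li]Cc1ncccc1C#N | intermediate (not isolated)
4 | 2-(3-bromobut-3-en-1-yl)pyridine-3-carbonitrile | C=C(Br)CCc1ncccc1C#N | intermediate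
5 | (3,4-dimethoxyphenyl)boronic acid | COc1ccc(B(O)O)cc1OC | starting material
6 | 2-[3-(3,4-dimethoxyphenyl)but-3-en-1-yl]pyridine-3-carbonitrile | C=C(CCc1ncccc1C#N)c1ccc(OC)c(OC)c1 | intermediate
7 | N-(diisobutylalumanyl)-1-{2-[3-(3,4-dimethoxyphenyl)but-3-en-1-yl]pyridin-3-yl}methanimine | CC(C)C[Al](CC(C)C)N=Cc1cccnc1CCC(=C)c1ccc(OC)c(OC)c1 | intermediate (not isolated)
8 | 2-[3-(3,4-dimethoxyphenyl)but-3-en-1-yl]pyridine-3-carbaldehyde | C=C(CCc1ncccc1C=O)c1ccc(OC)c(OC)c1 | intermediate
9 | 1-phenylethan-1-amine (one enantiomer; hand of the auxiliary not drawn here or in 11–15) | CC(N)c1ccccc1 | starting material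
10 | ethyl bromoacetate | CCOC(=O)CBr | starting material
11 | ethyl N-(1-phenylethyl)glycinate | CCOC(=O)CNC(C)c1ccccc1 | intermediate
12 | N-(1-phenylethyl)glycine | CC(NCC(=O)O)c1ccccc1 | intermediate
13 | 2-{2-[3-(3,4-dimethoxyphenyl)but-3-en-1-yl]pyridin-3-yl}-3-(1-phenylethyl)-1,3-oxazolidin-5-one (mixture at C2) | O=C1CN(C(C)c2ccccc2)C(O1)c1cccnc1CCC(=C)c1ccc(OC)c(OC)c1 | intermediate (not isolated)
14 | azomethine ylide: N-methylidene-N-(1-phenylethyl)iminium with the carbanion on the pyridin-3-ylmethyl carbon of the 2-[3-(3,4-dimethoxyphenyl)but-3-en-1-yl]pyridin-3-yl unit | C=[N+](C(C)c1ccccc1)[CH-]c1cccnc1CCC(=C)c1ccc(OC)c(OC)c1 | intermediate (not isolated)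
15 | (3aS,9bR)-3a-(3,4-dimethoxyphenyl)-1-(1-phenylethyl)-2,3,3a,4,5,9b-hexahydro-1H-pyrrolo[2,3-f]quinoline (cis-fused) | COc1ccc([C@]23CCN(C(C)c4ccccc4)[C@H]2c2cccnc2CC3)cc1OC | intermediate
16 | (3aS,9bR)-3a-(3,4-dimethoxyphenyl)-2,3,3a,4,5,9b-hexahydro-1H-pyrrolo[2,3-f]quinoline | COc1ccc([C@]23CCN[C@H]2c2cccnc2CC3)cc1OC | intermediate (not isolated)
17 | 2-[(6S)-6-(3,4-dimethoxyphenyl)-5,6,7,8-tetrahydroquinolin-6-yl]ethan-1-amine | COc1ccc([C@@]2(CCN)CCc3ncccc3C2)cc1OC | intermediate
18 | N-{2-[(6S)-6-(3,4-dimethoxyphenyl)-5,6,7,8-tetrahydroquinolin-6-yl]ethyl}formamide | COc1ccc([C@@]2(CCNC=O)CCc3ncccc3C2)cc1OC | intermediate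
19 | sodium salt of 18 deprotonated at the formamide nitrogen | COc1ccc([C@@]2(CC[N-]C=O)CCc3ncccc3C2)cc1OC.[Na+] | intermediate (not isolated)
20 | N-{2-[(6S)-6-(3,4-dimethoxyphenyl)-5,6,7,8-tetrahydroquinolin-6-yl]ethyl}-N-methylformamide | COc1ccc([C@@]2(CCN(C)C=O)CCc3ncccc3C2)cc1OC | target

## Step count and least certain steps

Total step count: 9. Longest linear sequence: 7 steps (1, 2, 3, 6, 7, 8, 9); steps 4 and 5 form the short second branch.

**Step 6 (key step).**
- What may go wrong: poor facial selectivity. The 1-phenylethyl group differentiates the two alkene faces only through a methyl/phenyl difference at some distance from the forming bonds, so attack on the undesired face may compete strongly. Capture of the ylide by a second aldehyde molecule would also lower the conversion to cycloadduct.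
- Fallback: give up auxiliary control and take the configuration from a separation of enantiomers. Setting out from 8, condensation with commercial N-benzylglycine under the conditions of step 6 should give the racemic cis-fused N-benzyl cycloadduct F1. Hydrogenolysis as in step 7 would give the racemic primary amine F2. Preparative chromatography of F2 on a chiral stationary phase would deliver the (S)-enantiomer, which is 17, where the route is rejoined.

**Step 7.**
- What may go wrong: stalling after loss of the auxiliary. The remaining picolylic C–N bond then belongs to a secondary amine on an electron-poor, neopentyl-like carbon and is cleaved more slowly. Forcing acidic conditions may start to saturate the pyridine ring.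
- Fallback: restore a tertiary amine, which is hydrogenolysed more readily, and introduce the methyl group at the same time. Setting out from 15, hydrogenolysis under mild neutral conditions (H2, Pd(OH)2/C, MeOH, rt) is stopped at 16, which is now isolated. Reductive methylation (aq. CH2O, NaBH(OAc)3) gives the N-methyl tricycle F3. Acid-promoted hydrogenolysis of F3 (H2, Pd(OH)2/C, AcOH) gives the secondary N-methyl amine F4. Formylation of F4 with ethyl formate returns the route at 20, bypassing steps 8 and 9.

**Step 1.**
- What may go wrong: self-condensation of the lithiated picoline with the nitrile of a second molecule, and double alkylation through proton exchange between product and carbanion.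
- Fallback: carry the aldehyde as an acetal, which no carbanion can attack. Setting out from 2 and 5, commercial 2-methylpyridine-3-carbaldehyde is converted to its dimethyl acetal F5 (HC(OMe)3, MeOH, TsOH). Lateral lithiation with LiN(iPr)2 and alkylation with 2 gives the bromoalkene acetal F6. Suzuki–Miyaura coupling with 5 gives the styrene acetal F7. Aqueous HCl unmasks the aldehyde and returns the route at 8.

**Step 9.**
- What may go wrong: competing quaternisation of the pyridine nitrogen or O-methylation of the amidate if the deprotonation is incomplete or excess iodomethane is present.
- Fallback: let the formyl carbon itself become the methyl group, so that no alkylating agent is used. Setting out from 18, reduction with LiAlH4 (THF, reflux) gives the secondary N-methyl amine F4 already met in the fallback to step 7. Formylation with ethyl formate returns the route at 20.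

## Further compounds

F1 | step 6 | rac-(3aS,9bR)-1-benzyl-3a-(3,4-dimethoxyphenyl)-2,3,3a,4,5,9b-hexahydro-1H-pyrrolo[2,3-f]quinoline (racemate, relative configuration shown) | COc1ccc([C@]23CCN(Cc4ccccc4)[C@H]2c2cccnc2CC3)cc1OC
F2 | step 6 | rac-2-[6-(3,4-dimethoxyphenyl)-5,6,7,8-tetrahydroquinolin-6-yl]ethan-1-amine (racemate) | COc1ccc(C2(CCN)CCc3ncccc3C2)cc1OC
F3 | step 7 | (3aS,9bR)-3a-(3,4-dimethoxyphenyl)-1-methyl-2,3,3a,4,5,9b-hexahydro-1H-pyrrolo[2,3-f]quinoline | COc1ccc([C@]23CCN(C)[C@H]2c2cccnc2CC3)cc1OC
F4 | step 7 | 2-[(6S)-6-(3,4-dimethoxyphenyl)-5,6,7,8-tetrahydroquinolin-6-yl]-N-methylethan-1-amine | COc1ccc([C@@]2(CCNC)CCc3ncccc3C2)cc1OC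
F5 | step 1 | 3-(dimethoxymethyl)-2-methylpyridine | COC(OC)c1cccnc1C
F6 | step 1 | 2-(3-bromobut-3-en-1-yl)-3-(dimethoxymethyl)pyridine | COC(OC)c1cccnc1CCC(Br)=C
F7 | step 1 | 2-[3-(3,4-dimethoxyphenyl)but-3-en-1-yl]-3-(dimethoxymethyl)pyridine | COC(OC)c1cccnc1CCC(=C)c1ccc(OC)c(OC)c1
F0 | step 9 | none | none
A1 | alternative 1 | 2-(3,4-dimethoxyphenyl)prop-2-enal | C=C(C=O)c1ccc(OC)c(OC)c1
A2 | alternative 1 | (1E)-3-{[tert-butyl(dimethyl)silyl]oxy}-N,N-dimethylbuta-1,3-dien-1-amine | CN(C)/C=C/C(=C)O[Si](C)(C)C(C)(C)C
A3 | alternative 1 | (1S)-1-(3,4-dimethoxyphenyl)-4-oxocyclohex-2-ene-1-carbaldehyde | COc1ccc([C@@]2(C=O)C=CC(=O)CC2)cc1OC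
A4 | alternative 2 | tert-butyl {2-[3-(3-bromopyridin-2-yl)-1-(3,4-dimethoxyphenyl)-3-hydroxycyclobutyl]ethyl}methylcarbamate (achiral; drawn as the diastereomer with hydroxyl and aryl cis) | COc1ccc([C@]2(CCN(C)C(=O)OC(C)(C)C)C[C@@](O)(c3ncccc3Br)C2)cc1OC
A5 | alternative 2 | tert-butyl {2-[(6S)-6-(3,4-dimethoxyphenyl)-8-oxo-5,6,7,8-tetrahydroquinolin-6-yl]ethyl}methylcarbamate | COc1ccc([C@@]2(CCN(C)C(=O)OC(C)(C)C)CC(=O)c3ncccc3C2)cc1OC
A6 | alternative 3 | 3-[2-(3,4-dimethoxyphenyl)-2-ethenylbut-3-en-1-yl]pyridine | C=CC(C=C)(Cc1cccnc1)c1ccc(OC)c(OC)c1
A7 | alternative 3 | (6S)-6-(3,4-dimethoxyphenyl)-6-ethenyl-5,6,7,8-tetrahydroquinoline | COc1ccc([C@@]2(C=C)CCc3ncccc3C2)cc1OC
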